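The unit I counted in was the turnover: one turnover is a fall of [E] by a factor e, so a flask's count is the natural logarithm of E charged over E left. That is the natural measure for a fall that is pseudo-first-order in E. I had to place D in five flasks, and here is what I had.

| flask | E | J | remark | time |
|---|---|---|---|---|
| Monday's | 0.012 M | 0.020 mM | run made earlier |  |
| Thursday's | 0.012 M | 0.44 mM | run made earlier |  |
| Wednesday's | 0.0045 M | 0.16 mM | run made earlier |  |
| theta | 0.012 M | 0.16 mM |  | 20 min |
| beta | 0.0080 M | 0.50 mM |  | 20 min |
| alpha | 0.0030 M | 0.60 mM |  | 20 min |
| gamma | 0.0060 M | 0.16 mM |  | 20 min |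
| delta | 0.0060 M | 0.040 mM |  | 20 min |

- Monday's (time / min: D / %, E / %): 3.00: 18.0, 82.5; 6.00: 28.3, 73.0; 8.00: 30.5, 69.0; 12.0: 36.4, 64.4; 15.0: 40.0, 61.6; 20.0: 42.2, 58.5
- Thursday's (time / min: D / %, E / %): 1.00: 47.4, 52.9; 3.00: 64.5, 33.4; 6.00: 71.9, 27.4; 8.00: 74.1, 27.1; 12.0: 76.0, 23.5; 15.0: 76.6, 22.4; 20.0: 78.2, 18.9
- Wednesday's (time / min: D / %, E / %): 4.00: 55.1, 44.2; 8.00: 64.5, 33.5; 12.0: 69.9, 31.3; 15.0: 70.6, 27.2; 20.0: 74.4, 26.6

(standard deviation of a reading: 1 percentage point)

1. the flasks put in order of amount of D, in percent of the E charged, best first, at 20 min (theta / beta / alpha / gamma / delta)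
2. the same order at 2.5 h (theta / beta / alpha / gamma / delta)
3. the amount of D, in percent of the E charged of the flask you put first, at 20 min
4. the amount of D, in percent of the E charged of the flask you put last, at 20 min

- the numbers in the tables scatter with a standard deviation of 1 percentage point

I read the last row of each table, at 20 min, and turned D into a count, taking E left as what D had not taken. Monday's run, with 42.2% of D, had counted 0.548. Thursday's run, with the same charge of E, had 78.2% of D and counted 1.52. So 22.0 times the J bought 0.972 more turnovers. I drew a straight line of count against the logarithm of charged [J] through these two runs, both charged with 0.012 M of E, and its slope is the gain, the turnovers won at 20 min for each factor e in charged [J]: 0.315.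

Wednesday's row tested the line. At Wednesday's J the line gave 1.20, but the run counted 1.36, which is 0.160 above it, with a charge of E lower than the other two. I took that reading, which carries the scatter of the run, as a possible lead for a low charge of E, and on it I put gamma ahead of theta, which share their J.

My line then gave delta 0.767 turnovers, or 53.6% of D, and theta 69.9%. For alpha it gave 1.62 turnovers, or 80.2%, but alpha's J lies beyond Thursday's, so that figure was an extrapolation. I ordered the flasks by J, gamma before theta, and kept that order at 2.5 h.

The forecast held that “conversion depends on initiator dose times time”. It gave alpha > beta > gamma > theta > delta at 20 min and alpha > beta > gamma > theta > delta at 2.5 h, with 80.7% for alpha and 59% for delta. We agreed on the order, but my delta stood lower.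

At 20 min the flasks stood in the order alpha > beta > gamma > theta > delta, and at 2.5 h in the order alpha > beta > gamma > theta > delta.

    E + J → Q (k = 0.270 /M/s)
    E + J → Z + D (k = 6.50 /M/s)
    E + Z → D + Z, rate k3*[Z]*[E] (k = 80.0 /M/s)
    2 Z → G (k = 150 /M/s)

Delta gave 53.0%, a count of 0.755 against my 0.767. Alpha gave 95.3%, a count, reckoned from D as before, of 3.06 against my 1.62. For a neighbour of delta charged with 1.6 × 10⁻⁵ M of J, the same line and gain give 0.478 turnovers, or 38.0% of D. At 20 min that neighbour held 40.0% of D, with E at 60.0%.

The numbers in the tables were computed from invented constants.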